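**Plan**

1. The retrosynthesis first cuts the four aryl ester C–O bonds on the central ring (acetate on C1, 3-phenylpropanoate on C2, (R)-3-hydroxybutanoates on C4 and C5) and the four benzyl ethers, leaving a 3,6-diaryl tetraoxygenated benzene with graded protection.
2. Enabling feature: in the central benzene ring, aryl-bearing C3 lies between oxygenated C2 and C4, and the oxygens on C1 and C5 are meta and flank aryl-bearing C6. This is the imprint of a folded 1,3,5-triketone, so C3–C4 and C2–C3 are cut to give a 3-aryl-1,5-dialkoxypentane-2,4-dione and methyl 4-(benzyloxy)benzoate, whose ester carbon becomes C3.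
3. The diketone is cut at its benzylic carbon into a benzyl ketone (benzyl Grignard reagent plus a glycolic Weinreb amide) and a second glycolic acid unit; the two glycolate oxygens carry different acetals (THP for C4, MOM for C2).
4. Forward: the chain is joined in steps 1–6, and the central ring (the only ring made) closes in step 7 by Claisen acylation and aldol aromatisation. The oxygens are then addressed in the order C4/C5 bridge, C1 acetate, C4/C5 esters, C2 ester, and all benzyl groups fall in the last step.
5. Stereochemistry: both stereocentres are those of methyl (R)-3-hydroxybutanoate (chiral pool), carried as the O-benzyl acid; no stereocentre is created or touched in the route.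

Key step: step 7

Remark: central-ring locants C1–C6 are those of the target throughout; because the two outer rings and the two hydroxybutanoates are identical, exchanging acetate and phenylpropanoate between C1 and C2 gives the same compound, so acyl migration between these two oxygens is harmless; THP (oxan-2-yl) compounds are carried as racemates at the acetal carbon.

**Step 1**
Reactants: 1 methyl glycolate
Product: 2 methyl 2-(oxan-2-yloxy)acetate
Conditions: 3,4-dihydro-2H-pyran, PPTS (cat.), CH2Cl2, rt
Reagents that add atoms: 3,4-dihydro-2H-pyran, C1=COCCC1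
Why: Acid-catalysed addition of the primary alcohol to the enol ether (tetrahydropyranylation) gives an acetal that tolerates the organomagnesium and amide-base steps ahead and can later be removed without loss of a MOM ether.

**Step 2**
Reactants: 2 methyl 2-(oxan-2-yloxy)acetate
Product: 3 N-methoxy-N-methyl-2-(oxan-2-yloxy)acetamide
Conditions: MeNH(OMe)·HCl, iPrMgCl, THF, −20 → 0 °C
Reagents that add atoms: N,O-dimethylhydroxylamine hydrochloride, CNOC.Cl
Why: The magnesium amide of N,O-dimethylhydroxylamine formed with iPrMgCl converts a methyl ester directly into the Weinreb amide (ester aminolysis), and the acetal is inert to it.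

**Step 3**
Reactants: 4 4-(benzyloxy)benzyl chloride; 3 N-methoxy-N-methyl-2-(oxan-2-yloxy)acetamide
Product: 6 1-[4-(benzyloxy)phenyl]-3-(oxan-2-yloxy)propan-2-one, via 4-(benzyloxy)benzylmagnesium chloride 5 (not isolated)
Conditions: Mg (I2-activated), THF, slow addition of 4, 0 °C → rt; then 3, THF, −20 → 0 °C; aq NH4Cl
Reagents that add atoms: none
Why: The benzylic chloride inserts Mg and the Grignard reagent adds only once to the amide because the magnesium chelate of the tetrahedral adduct survives until the quench (Weinreb ketone synthesis); slow addition at high dilution limits Wurtz coupling.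

**Step 4**
Reactants: 1 methyl glycolate
Product: 7 methyl 2-(methoxymethoxy)acetate
Conditions: MOMCl, iPr2NEt, CH2Cl2, 0 °C → rt
Reagents that add atoms: chloromethyl methyl ether, COCCl
Why: O-Alkylation of the alcohol with the chloromethyl ether under amine base (MOM protection) is standard for α-hydroxy esters.

**Step 5**
Reactants: 7 methyl 2-(methoxymethoxy)acetate
Product: 8 2-(methoxymethoxy)acetic acid
Conditions: LiOH·H2O, THF/H2O, 0 °C → rt; 1 M HCl to pH 3, 0 °C
Reagents that add atoms: lithium hydroxide, [Li+].[OH-]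
Why: Saponification of an unhindered methyl ester; the MOM acetal is stable to base and to brief cold acidification.

**Step 6**
Reactants: 8 2-(methoxymethoxy)acetic acid; 6 1-[4-(benzyloxy)phenyl]-3-(oxan-2-yloxy)propan-2-one
Product: 10 3-[4-(benzyloxy)phenyl]-1-(methoxymethoxy)-5-(oxan-2-yloxy)pentane-2,4-dione, via (methoxymethoxy)acetyl imidazolide 9 (not isolated)
Conditions: 8, CDI, THF, rt; separately 6, LiN(SiMe3)2 (3.2 equiv), THF, −78 °C; then solution of 9, −78 → 0 °C; aq NH4Cl
Reagents that add atoms: none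
Why: Deprotonation of 6 should occur at the benzylic α-carbon, by far the more acidic site, and the lithium enolate is acylated on carbon by the N-acylimidazole (Claisen-type C-acylation of a preformed enolate), the surplus base absorbing the imidazole from CDI and converting the acidic 2-aryl-1,3-diketone into its enolate as it forms.

**Step 7**
Reactants: 10 3-[4-(benzyloxy)phenyl]-1-(methoxymethoxy)-5-(oxan-2-yloxy)pentane-2,4-dione; 11 methyl 4-(benzyloxy)benzoate
Product: 14 2,5-bis[4-(benzyloxy)phenyl]-4-(methoxymethoxy)-6-(oxan-2-yloxy)benzene-1,3-diol, via MOM-side triketone 12 (not isolated), via THP-side triketone 13 (not isolated)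
Conditions: LiN(iPr)2 (3.3 equiv), THF, −78 → 0 °C; 11, 0 °C → rt; then degassed 2 M aq KOH/MeOH, 45 °C, Ar; aq NH4Cl to pH 6–7
Reagents that add atoms: none
Why: LiN(iPr)2 first forms the diketonate at the aryl-bearing carbon and then removes a proton from one alkoxymethyl terminus, and the terminal carbanion of this dianion attacks the ester carbonyl of 11 with loss of methoxide to give the 1,3,5-triketone (Claisen acylation, C3–C4), the third equivalent of base taking up the new acidic proton. In hydroxide/methanol the enolate of the remaining alkoxymethyl terminus adds to the aryl ketone carbonyl (intramolecular aldol, C2–C3), and loss of water followed by enolisation of the two remaining ring ketones gives the benzene ring without any change of oxidation level. The closest known reaction type is the terminal aroylation of β-diketone dianions to 1,3,5-triketones and their alkali-induced cyclisation to resorcinols. The one ring formed, the central benzene ring, closes in the 6-(enolendo)-exo-trig mode, and no stereocentre is created. Two selectivities are needed: closure through carbon and not oxygen, which the basic medium should secure because the 4-pyranone requires acid-promoted dehydration of a hemiketal whereas the aldol product drains irreversibly into the phenoxide, and site of acylation, which is immaterial because triketones 12 and 13 fold to the same arene with the ester carbon at C3, para to C6. The ketone oxygens end as the free hydroxyls on C1 and C5 and the acetal oxygens on C2 (MOM) and C4 (THP), which is the differentiation used downstream.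

**Step 8**
Reactants: 14 2,5-bis[4-(benzyloxy)phenyl]-4-(methoxymethoxy)-6-(oxan-2-yloxy)benzene-1,3-diol
Product: 15 3,6-bis[4-(benzyloxy)phenyl]-5-(methoxymethoxy)benzene-1,2,4-triol
Conditions: PPTS (cat.), degassed MeOH/THF, rt → 40 °C, Ar
Reagents that add atoms: none
Why: Acetal exchange with methanol under pyridinium catalysis removes the aryl THP ether while the less labile aryl MOM ether and the benzyl ethers persist; the electron-rich triol is kept under argon and used at once.

**Step 9**
Reactants: 15 3,6-bis[4-(benzyloxy)phenyl]-5-(methoxymethoxy)benzene-1,2,4-triol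
Product: 16 4,7-bis[4-(benzyloxy)phenyl]-2,2-di-tert-butyl-6-(methoxymethoxy)-1,3,2-benzodioxasilol-5-ol
Conditions: tBu2Si(OTf)2 (1.05 equiv), 2,6-lutidine, CH2Cl2, −40 → 0 °C, Ar
Reagents that add atoms: di-tert-butylsilyl bis(trifluoromethanesulfonate), CC(C)(C)[Si](OS(=O)(=O)C(F)(F)F)(OS(=O)(=O)C(F)(F)F)C(C)(C)C
Why: Only the adjacent hydroxyls on C4 and C5 can be joined in a five-membered dioxasilole (cyclic silylene formation of a catechol), and the hydrogen-bonded catechol is the most acidic site, so one equivalent of the bis-triflate should leave the C1 hydroxyl free.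

**Step 10**
Reactants: 16 4,7-bis[4-(benzyloxy)phenyl]-2,2-di-tert-butyl-6-(methoxymethoxy)-1,3,2-benzodioxasilol-5-ol
Product: 17 4,7-bis[4-(benzyloxy)phenyl]-2,2-di-tert-butyl-6-(methoxymethoxy)-1,3,2-benzodioxasilol-5-yl acetate
Conditions: Ac2O, pyridine, DMAP (cat.), CH2Cl2, 0 °C → rt
Reagents that add atoms: acetic anhydride, CC(=O)OC(C)=O
Why: DMAP-catalysed acylation of the single remaining, doubly ortho-substituted phenol; silylene, MOM and benzyl ethers are inert.

**Step 11**
Reactants: 17 4,7-bis[4-(benzyloxy)phenyl]-2,2-di-tert-butyl-6-(methoxymethoxy)-1,3,2-benzodioxasilol-5-yl acetate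
Product: 18 2,5-bis[4-(benzyloxy)phenyl]-3,4-dihydroxy-6-(methoxymethoxy)phenyl acetate
Conditions: HF·pyridine, pyridine, THF, 0 °C, Ar
Reagents that add atoms: none
Why: Fluoride-driven desilylation cleaves both Si–O bonds, and buffered HF·pyridine neither cleaves nor moves the aryl acetate, whose ring neighbours (C2–OMOM, C6–aryl) offer no free hydroxyl.

**Step 12**
Reactants: 19 methyl (R)-3-hydroxybutanoate
Product: 20 methyl (R)-3-(benzyloxy)butanoate
Conditions: benzyl 2,2,2-trichloroacetimidate, TfOH (cat.), cyclohexane/CH2Cl2, 0 °C → rt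
Reagents that add atoms: benzyl 2,2,2-trichloroacetimidate, N=C(OCc1ccccc1)C(Cl)(Cl)Cl
Why: Acid-catalysed O-benzylation with the trichloroacetimidate avoids the basic conditions that cause retro-aldol or β-elimination in a β-hydroxy ester, and the stereocentre, not involved in bond making, keeps its R configuration.

**Step 13**
Reactants: 20 methyl (R)-3-(benzyloxy)butanoate
Product: 21 (R)-3-(benzyloxy)butanoic acid
Conditions: LiOH·H2O, THF/MeOH/H2O, 0 °C → rt; 1 M HCl
Reagents that add atoms: lithium hydroxide, [Li+].[OH-]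
Why: Saponification of the methyl ester; the carboxylate formed resists β-elimination and the stereocentre is untouched.

**Step 14**
Reactants: 18 2,5-bis[4-(benzyloxy)phenyl]-3,4-dihydroxy-6-(methoxymethoxy)phenyl acetate; 21 (R)-3-(benzyloxy)butanoic acid
Product: 22 4-(acetyloxy)-3,6-bis[4-(benzyloxy)phenyl]-5-(methoxymethoxy)-1,2-phenylene bis[(3R)-3-(benzyloxy)butanoate]
Conditions: 21 (2.6 equiv), DCC, DMAP, CH2Cl2, 0 °C → rt, Ar
Reagents that add atoms: none
Why: Carbodiimide/DMAP coupling (Steglich esterification) acylates both catechol hydroxyls through the N-acylpyridinium ion, which copes with ortho-substituted phenols, and the stereocentre, β to the carbonyl, is not at risk.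

**Step 15**
Reactants: 22 4-(acetyloxy)-3,6-bis[4-(benzyloxy)phenyl]-5-(methoxymethoxy)-1,2-phenylene bis[(3R)-3-(benzyloxy)butanoate]
Product: 23 4-(acetyloxy)-3,6-bis[4-(benzyloxy)phenyl]-5-hydroxy-1,2-phenylene bis[(3R)-3-(benzyloxy)butanoate]
Conditions: TFA/CH2Cl2 (1:5), H2O (2 equiv), 0 °C
Reagents that add atoms: none
Why: Acid-catalysed hydrolysis of the aryl MOM acetal; aryl esters and benzyl ethers should withstand cold dilute trifluoroacetic acid for the short time needed, and migration of the acetyl group to the freed neighbouring hydroxyl would give the same compound.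

**Step 16**
Reactants: 23 4-(acetyloxy)-3,6-bis[4-(benzyloxy)phenyl]-5-hydroxy-1,2-phenylene bis[(3R)-3-(benzyloxy)butanoate]
Product: 24 4-(acetyloxy)-3,6-bis[4-(benzyloxy)phenyl]-5-[(3-phenylpropanoyl)oxy]-1,2-phenylene bis[(3R)-3-(benzyloxy)butanoate]
Conditions: 3-phenylpropanoyl chloride, pyridine, DMAP (cat.), CH2Cl2, 0 °C → rt
Reagents that add atoms: 3-phenylpropanoyl chloride, O=C(Cl)CCc1ccccc1
Why: Acylation of the last phenol with the acid chloride under nucleophilic catalysis, pyridine being too weak a base to eliminate benzyl alcohol from the β-benzyloxy esters.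

**Step 17**
Reactants: 24 4-(acetyloxy)-3,6-bis[4-(benzyloxy)phenyl]-5-[(3-phenylpropanoyl)oxy]-1,2-phenylene bis[(3R)-3-(benzyloxy)butanoate]
Product: 25 Curtisian V
Conditions: H2 (1 atm), 20% Pd(OH)2/C, EtOAc/THF, rt
Reagents that add atoms: none
Why: Palladium-catalysed hydrogenolysis cleaves the two aryl and two alkyl benzyl ethers at their benzylic C–O bonds in one neutral operation that leaves the four aryl esters and the two R-configured carbinol centres untouched.

**Compound list**

1 | methyl glycolate | COC(=O)CO | starting material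
2 | methyl 2-(oxan-2-yloxy)acetate (racemic) | COC(=O)COC1CCCCO1 | intermediate
3 | N-methoxy-N-methyl-2-(oxan-2-yloxy)acetamide (racemic) | CON(C)C(=O)COC1CCCCO1 | intermediate
4 | 4-(benzyloxy)benzyl chloride | ClCc1ccc(OCc2ccccc2)cc1 | starting material
5 | 4-(benzyloxy)benzylmagnesium chloride | Cl[Mg]Cc1ccc(OCc2ccccc2)cc1 | intermediate
6 | 1-[4-(benzyloxy)phenyl]-3-(oxan-2-yloxy)propan-2-one (racemic) | O=C(Cc1ccc(OCc2ccccc2)cc1)COC1CCCCO1 | intermediate
7 | methyl 2-(methoxymethoxy)acetate | COCOCC(=O)OC | intermediate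
8 | 2-(methoxymethoxy)acetic acid | COCOCC(=O)O | intermediate
9 | 1-(imidazol-1-yl)-2-(methoxymethoxy)ethan-1-one | COCOCC(=O)n1ccnc1 | intermediate
10 | 3-[4-(benzyloxy)phenyl]-1-(methoxymethoxy)-5-(oxan-2-yloxy)pentane-2,4-dione (stereoisomer and tautomer mixture) | COCOCC(=O)C(c1ccc(OCc2ccccc2)cc1)C(=O)COC1CCCCO1 | intermediate
11 | methyl 4-(benzyloxy)benzoate | COC(=O)c1ccc(OCc2ccccc2)cc1 | starting material
12 | 1,4-bis[4-(benzyloxy)phenyl]-2-(methoxymethoxy)-6-(oxan-2-yloxy)hexane-1,3,5-trione (stereoisomer mixture) | O=C(c1ccc(OCc2ccccc2)cc1)C(OCOC)C(=O)C(c1ccc(OCc2ccccc2)cc1)C(=O)COC1CCCCO1 | intermediate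
13 | 1,4-bis[4-(benzyloxy)phenyl]-6-(methoxymethoxy)-2-(oxan-2-yloxy)hexane-1,3,5-trione (stereoisomer mixture) | O=C(c1ccc(OCc2ccccc2)cc1)C(OC1CCCCO1)C(=O)C(c1ccc(OCc2ccccc2)cc1)C(=O)COCOC | intermediate
14 | 2,5-bis[4-(benzyloxy)phenyl]-4-(methoxymethoxy)-6-(oxan-2-yloxy)benzene-1,3-diol (racemic) | Oc1c(OCOC)c(-c2ccc(OCc3ccccc3)cc2)c(OC2CCCCO2)c(O)c1-c1ccc(OCc2ccccc2)cc1 | intermediate
15 | 3,6-bis[4-(benzyloxy)phenyl]-5-(methoxymethoxy)benzene-1,2,4-triol | Oc1c(OCOC)c(-c2ccc(OCc3ccccc3)cc2)c(O)c(O)c1-c1ccc(OCc2ccccc2)cc1 | intermediate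
16 | 4,7-bis[4-(benzyloxy)phenyl]-2,2-di-tert-butyl-6-(methoxymethoxy)-1,3,2-benzodioxasilol-5-ol | Oc1c(OCOC)c(-c2ccc(OCc3ccccc3)cc2)c2O[Si](C(C)(C)C)(C(C)(C)C)Oc2c1-c1ccc(OCc2ccccc2)cc1 | intermediate
17 | 4,7-bis[4-(benzyloxy)phenyl]-2,2-di-tert-butyl-6-(methoxymethoxy)-1,3,2-benzodioxasilol-5-yl acetate | CC(=O)Oc1c(OCOC)c(-c2ccc(OCc3ccccc3)cc2)c2O[Si](C(C)(C)C)(C(C)(C)C)Oc2c1-c1ccc(OCc2ccccc2)cc1 | intermediate
18 | 2,5-bis[4-(benzyloxy)phenyl]-3,4-dihydroxy-6-(methoxymethoxy)phenyl acetate | CC(=O)Oc1c(OCOC)c(-c2ccc(OCc3ccccc3)cc2)c(O)c(O)c1-c1ccc(OCc2ccccc2)cc1 | intermediate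
19 | methyl (R)-3-hydroxybutanoate | COC(=O)C[C@@H](C)O | starting material
20 | methyl (R)-3-(benzyloxy)butanoate | COC(=O)C[C@@H](C)OCc1ccccc1 | intermediate
21 | (R)-3-(benzyloxy)butanoic acid | OC(=O)C[C@@H](C)OCc1ccccc1 | intermediate
22 | 4-(acetyloxy)-3,6-bis[4-(benzyloxy)phenyl]-5-(methoxymethoxy)-1,2-phenylene bis[(3R)-3-(benzyloxy)butanoate] | CC(=O)Oc1c(OCOC)c(-c2ccc(OCc3ccccc3)cc2)c(OC(=O)C[C@@H](C)OCc2ccccc2)c(OC(=O)C[C@@H](C)OCc2ccccc2)c1-c1ccc(OCc2ccccc2)cc1 | intermediate
23 | 4-(acetyloxy)-3,6-bis[4-(benzyloxy)phenyl]-5-hydroxy-1,2-phenylene bis[(3R)-3-(benzyloxy)butanoate] | CC(=O)Oc1c(O)c(-c2ccc(OCc3ccccc3)cc2)c(OC(=O)C[C@@H](C)OCc2ccccc2)c(OC(=O)C[C@@H](C)OCc2ccccc2)c1-c1ccc(OCc2ccccc2)cc1 | intermediate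
24 | 4-(acetyloxy)-3,6-bis[4-(benzyloxy)phenyl]-5-[(3-phenylpropanoyl)oxy]-1,2-phenylene bis[(3R)-3-(benzyloxy)butanoate] | CC(=O)Oc1c(OC(=O)CCc2ccccc2)c(-c2ccc(OCc3ccccc3)cc2)c(OC(=O)C[C@@H](C)OCc2ccccc2)c(OC(=O)C[C@@H](C)OCc2ccccc2)c1-c1ccc(OCc2ccccc2)cc1 | intermediate
25 | Curtisian V, 4-(acetyloxy)-3,6-bis(4-hydroxyphenyl)-5-[(3-phenylpropanoyl)oxy]-1,2-phenylene bis[(3R)-3-hydroxybutanoate] | CC(=O)Oc1c(OC(=O)CCc2ccccc2)c(-c2ccc(O)cc2)c(OC(=O)C[C@@H](C)O)c(OC(=O)C[C@@H](C)O)c1-c1ccc(O)cc1 | target

**Step count and risks**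

Total step count: 17. Longest linear sequence: 13 steps (steps 1, 2, 3, 6, 7, 8, 9, 10, 11, 14, 15, 16, 17, from methyl glycolate).

The three steps most likely to fail:

Step 7. Acylation of the dianion by the electron-rich, weakly electrophilic aryl ester may be outrun by proton transfer from the triketone as it forms and by self-condensation. The hindered aldol closure onto a deactivated aryl ketone may also lag behind retro-Claisen cleavage by hydroxide. The fallback sets out from 10. Its dianion (LiN(iPr)2, 2.1 equiv, THF, −78 °C) is added to commercial 4-(benzyloxy)benzaldehyde, an aldol addition that forms no acidic product. This should give 1,4-bis[4-(benzyloxy)phenyl]-1-hydroxy-2-(methoxymethoxy)-6-(oxan-2-yloxy)hexane-3,5-dione F1 and its regioisomer 1,4-bis[4-(benzyloxy)phenyl]-1-hydroxy-6-(methoxymethoxy)-2-(oxan-2-yloxy)hexane-3,5-dione F2. MnO2 in CH2Cl2 oxidises the benzylic carbinol of both to the triketones 12 and 13, now isolated. These are closed in a separate operation with Cs2CO3 in dry DMF, without hydroxide, and the route is rejoined at 14.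

Step 9. The first Si–O bond may form at the lone C1 hydroxyl, which cannot close a ring, so that open-chain silyl ethers and doubly silylated material arise; the triol may also oxidise in air to a hydroxyquinone during handling. The fallback sets out from 15 and replaces the irreversible silylation by a reversible condensation that only a catechol can complete. Phenylboronic acid (toluene, 4 Å sieves) should give 4,7-bis[4-(benzyloxy)phenyl]-6-(methoxymethoxy)-2-phenyl-1,3,2-benzodioxaborol-5-ol F3. Acetylation (Ac2O, pyridine) gives 4,7-bis[4-(benzyloxy)phenyl]-6-(methoxymethoxy)-2-phenyl-1,3,2-benzodioxaborol-5-yl acetate F4. Exchange of the boronate with pinacol releases the catechol, and the route is rejoined at 18.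

Step 6. The benzylic enolate may be acylated on oxygen to an enol ester, or be quenched by proton transfer before C-acylation. The fallback sets out from 6 and 7 and makes the C–C bond by aldol addition instead of acylation. Ester 7 is reduced with iBu2AlH at −78 °C to 2-(methoxymethoxy)acetaldehyde F5. The lithium enolate of 6 is added to it to give 3-[4-(benzyloxy)phenyl]-4-hydroxy-5-(methoxymethoxy)-1-(oxan-2-yloxy)pentan-2-one F6. Dess–Martin periodinane oxidises this β-hydroxy ketone to the diketone, and the route is rejoined at 10.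

**Further compounds**

F1 | step 7 | 1,4-bis[4-(benzyloxy)phenyl]-1-hydroxy-2-(methoxymethoxy)-6-(oxan-2-yloxy)hexane-3,5-dione | OC(c1ccc(OCc2ccccc2)cc1)C(OCOC)C(=O)C(c1ccc(OCc2ccccc2)cc1)C(=O)COC1CCCCO1
F2 | step 7 | 1,4-bis[4-(benzyloxy)phenyl]-1-hydroxy-6-(methoxymethoxy)-2-(oxan-2-yloxy)hexane-3,5-dione | OC(c1ccc(OCc2ccccc2)cc1)C(OC1CCCCO1)C(=O)C(c1ccc(OCc2ccccc2)cc1)C(=O)COCOC
F3 | step 9 | 4,7-bis[4-(benzyloxy)phenyl]-6-(methoxymethoxy)-2-phenyl-1,3,2-benzodioxaborol-5-ol | Oc1c(OCOC)c(-c2ccc(OCc3ccccc3)cc2)c2OB(c3ccccc3)Oc2c1-c1ccc(OCc2ccccc2)cc1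
F4 | step 9 | 4,7-bis[4-(benzyloxy)phenyl]-6-(methoxymethoxy)-2-phenyl-1,3,2-benzodioxaborol-5-yl acetate | CC(=O)Oc1c(OCOC)c(-c2ccc(OCc3ccccc3)cc2)c2OB(c3ccccc3)Oc2c1-c1ccc(OCc2ccccc2)cc1
F5 | step 6 | 2-(methoxymethoxy)acetaldehyde | COCOCC=O
F6 | step 6 | 3-[4-(benzyloxy)phenyl]-4-hydroxy-5-(methoxymethoxy)-1-(oxan-2-yloxy)pentan-2-one | COCOCC(O)C(c1ccc(OCc2ccccc2)cc1)C(=O)COC1CCCCO1
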